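# Total synthesis proposal for guanipiperazine A: aryne three-component coupling route

## Analysis of the target

Guanipiperazine A (26) is a guanine whose C8 is bonded to a benzene ring (ring A) that is part of a 14-membered meta,para-cyclophane. Ring A and a para-phenylene (ring B) are joined by an ether oxygen, and their benzylic CH2 groups sit on C5 and C2 of a piperazine. Ring A is 1,2,3,5-tetrasubstituted: C1 carries purine C8, C2 the free hydroxyl, C3 the oxygen to ring B, and C5 (para to the hydroxyl) the CH2 to the piperazine. The only stereocentres are piperazine C2 and C5; both are S, so the two benzyl arms are cis, as in a fully reduced cyclic dipeptide of two L-tyrosines. Sensitive features are the electron-rich phenol, two secondary amines, and an amphoteric, poorly soluble guanine with four N–H bonds. The cyclophane is strained (the span of the diaryl ether is longer than the cis-2,5 positions of a six-membered ring can bridge without bending the arenes), so any ring closure in the piperazine region is kinetically demanding. The second difficulty is the crowded C1/C2/C3 triad of ring A, which includes a C–C bond to C8 of a guanine. The plan rests on that triad: C1 (purinyl) and C2 (OH) are adjacent and C3 already carries the aryloxy group, so C1 and C2 can be the two carbons of an aryne whose neighbour is the aryloxy-bearing carbon.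

## Retrosynthetic reasoning

**26 to 24.** The last operation removes only protecting groups: the phenol MOM ether, the O6 2-(trimethylsilyl)ethyl group, the N9 SEM group (through the N9-hydroxymethyl stage 25) and both N2 4-methoxybenzyl groups. All are acid-labile, so the insoluble guanine, the free phenol and the free amines appear together at the very end. The forward step is one acidolysis followed by basic release of formaldehyde.

**24 to 23.** The two ring CH2 groups of the piperazine are traced back to lactam carbonyls. Amide bonds are the only piperazine bonds that can be closed from two α-amino acid arms without touching the stereocentres. The forward reaction is exhaustive reduction of the bis-lactam 23.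

**23 to 21, 20 and 19.** Both amide C–N bonds are cut. The diaryl ether is already present at this stage, so the macrocycle has to be closed in the piperazine region. The two cuts are head-to-tail equivalents, and whichever amide forms first, the same diketopiperazine results. The gain is an open-chain compound (19) whose two arms are functionally identical and can be built in the same operations. The forward reaction has to form a strained 14-membered lactam and then a six-membered one. It therefore uses two active esters (21) and releases both amines at high dilution (22). This is why the nitrogen protecting group is benzyloxycarbonyl, removed by neutral hydrogenolysis. A tert-butyl carbamate would need acid, which the phenol and purine protecting groups would not survive.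

**19 to 18.** The two C–H bonds at the stereocentres are removed. The centres are remote from each other and both S, so one chiral catalyst can set both by reagent control on the bis-enamide 18.

**18 to 16 and 17.** Both C=C bonds are cut, giving dialdehyde 16 and two equivalents of the glycine phosphonate 17, one for each aldehyde. The ring A aldehyde is para to the phenol oxygen. A phenoxide would switch it off as a vinylogous carboxylate, so the phenol has to be capped first.

**16 to 15 and 14.** These are functional-group changes only: acetal hydrolysis and phenol protection lead back to phenol 14.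

**14 to 8 and 4 (key disconnection).** The C8–C1 bond and the C2–O bond of ring A are cut together. Cutting only the C8–aryl bond (a cross-coupling) would require the oxygen and a halogen to be placed on neighbouring ring carbons in separate operations beforehand. Cutting both bonds lets one aryne carry the purine onto C1 and leave a carbanion on C2, exactly where oxygen is needed. The precursors are the fully protected purine 8 (lithiated at C8 to 9) and the chloro diaryl ether 4. The hydrogen of 4 that is flanked by chlorine and the aryloxy group is removed (10), and loss of chloride gives aryne 11. The forward reaction must control the site of deprotonation of 4, the direction of addition to 11, and the capture of aryllithium 12 by boron (13) before it is quenched. O6 carries a 2-(trimethylsilyl)ethyl ether and not a benzyl ether. Benzylic O–CH2 protons next to a purine invite anionic rearrangement under lithium amides, and a benzyl ether would be lost in the later hydrogenolysis.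

**8 to 7, 6 and 5.** Three standard operations on 2-amino-6-chloropurine (5) lead to 8: N9 alkylation, C6 substitution by an alkoxide, and double N2 benzylation. They remove every N–H and leave C8–H as the only acidic position.

**4 to 3, 1 and 2.** The diaryl ether C–O bond is cut on the ring B side, where a para-formyl group activates fluoride displacement. Phenol 1 and fluoroarene 2 give dialdehyde 3. Both aldehydes are masked as dimethyl acetals (4) so that they survive lithium amides and aryllithiums.

## Alternatives that were turned down

**Alternative 1: imidazole ring of the guanine built last.**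
- **Disconnection:** the C8–N7 and C8–N9 bonds.
- **Forward key step:** the macrocyclic salicylaldehyde A2 (piperazine nitrogens as tert-butyl carbamates) is condensed with the triaminopyrimidinone A3 at its 5-amino group. The resulting imine is ring-closed and dehydrogenated (FeCl3, a trivalent iron salt, or air in DMSO) to give the N,N'-protected natural product A1.
- **For:** the purine needs no protection or metalation. All macrocycle chemistry is done on the purine-free cyclophane A2 and its precursors, where the diaryl ether can be closed last by an Ullmann-type etherification. On macrocyclisation this alternative is stronger than the chosen route.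
- **Against:** A2 itself contains the contiguous CHO/OH/OAr triad, so the hard substitution pattern of ring A is only moved to another place and needs its own multi-step solution. A3 is air-sensitive and poorly soluble. The oxidative cyclisation has to run in the presence of an electron-rich phenol.
- **Comparison:** the chosen route offers in its place a single operation that installs the purine and the phenol oxygen on a cheap, flat diaryl ether, and a guanine that stays lipophilic until the last step.

**Alternative 2: cyclophane closed by directed C(sp3)–H arylation.**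
- **Disconnection:** the bond between ring B and its benzylic carbon.
- **Forward key step:** in the open-chain dipeptide A5, Pd(OAc)2 (divalent palladium) with AgOAc as iodide scavenger palladates a methyl C–H bond of the alanine residue under direction of its 8-aminoquinoline amide. Coupling of that carbon with the para-iodophenyl ether closes the 14-membered ring to give A4.
- **For:** both stereocentres come from the chiral pool, which is as strong as or stronger than catalytic hydrogenation. The ring is closed through a C–C bond and not through an amide.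
- **Against:** reductive elimination has to occur from a palladacycle held inside a strained cyclophane. The α-centre next to the directing amide can epimerise at the temperatures needed. The quinoline amide and the phthalimide must then be removed before the diketopiperazine can form. Most importantly, A4 contains neither the purine nor the hydroxyl-adjacent C–C bond, so the hardest bond of the target would remain to be made on a late, precious macrocycle.
- **Comparison:** the chosen route makes that bond first, on simple material, and gets both arms from one olefination–hydrogenation sequence.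

**Alternative 3: ring A made by benzannulation with macrocyclisation.**
- **Disconnection:** two C–C bonds of ring A.
- **Forward key step:** treated with NaOMe or DBU in dilute solution, A7 condenses within itself. The methylene carbons on either side of the ketone of its aryloxyacetoacetate arm attack the two electrophilic ends of its vinamidinium arm, two molecules of dimethylamine leave, and ring A appears as a methyl salicylate inside the macrocycle (A6).
- **For:** the regiochemistry of ring A is fixed by construction. The macrocycle closes while the future ring A carbons are still flexible, and aromatisation pays for the strain. On the thermodynamics of ring closure it is stronger than the chosen route.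
- **Against:** A7 is an unsymmetrical cis-2,5-disubstituted piperazine with two different, sensitive arms, which costs many steps. One of the two C–C bonds must form as a macrocyclisation in competition with oligomerisation. The ester of A6 still has to be converted into the guanine by a harsh condensation.
- **Comparison:** the chosen route is shorter to its key intermediate and uses two arms that are elaborated identically. It accepts a more demanding lactam closure in exchange.

Key step: step 6

## Conventions and assumption

- **Abbreviations in names:** Pur = 2-[bis(4-methoxybenzyl)amino]-6-[2-(trimethylsilyl)ethoxy]-9-{[2-(trimethylsilyl)ethoxy]methyl}-9H-purin-8-yl; SEM = [2-(trimethylsilyl)ethoxy]methyl; PMB = 4-methoxybenzyl; MOM = methoxymethyl; Cbz = benzyloxycarbonyl; Pfp = pentafluorophenyl; TMP = 2,2,6,6-tetramethylpiperidide.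
- **Assumption:** the N7–H form drawn for the guanine of the target is a tautomer of the N9–H form, so a protecting group on N9 leads to the same compound. Phosphonate 17 is used as the racemate, because its stereocentre becomes sp2 in step 9, and two molecules of it are consumed there.

## Route

Step 1
Reactants: 1 3-chloro-5-hydroxybenzaldehyde; 2 4-fluorobenzaldehyde
Product: 3 3-chloro-5-(4-formylphenoxy)benzaldehyde
Conditions: K2CO3, DMSO, 100 °C
Reagents that add atoms: none
Why: Nucleophilic aromatic substitution; the para-formyl group activates the C–F bond of 2, the phenoxide of 1 is the only nucleophile, and the unactivated aryl chloride of 1 (meta to its formyl group) is not displaced.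

Step 2
Reactants: 3 3-chloro-5-(4-formylphenoxy)benzaldehyde
Product: 4 1-chloro-3-(dimethoxymethyl)-5-[4-(dimethoxymethyl)phenoxy]benzene
Conditions: HC(OMe)3, MeOH, p-TsOH (cat.), rt; then Et3N
Reagents that add atoms: trimethyl orthoformate, COC(OC)OC; methanol, CO
Why: Acid-catalysed acetalisation driven by the orthoformate as water scavenger; both aldehydes are masked so that they tolerate the lithium amide and the aryllithiums of step 6.

Step 3
Reactants: 5 2-amino-6-chloropurine
Product: 6 6-chloro-9-{[2-(trimethylsilyl)ethoxy]methyl}-9H-purin-2-amine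
Conditions: SEMCl, K2CO3, DMF, 0 °C to rt
Reagents that add atoms: 2-(trimethylsilyl)ethoxymethyl chloride, C[Si](C)(C)CCOCCl
Why: N-Alkylation of the purine anion, which for 2-amino-6-chloropurine favours N9; the N7 isomer is removed by chromatography and the weakly nucleophilic exocyclic amine does not compete.

Step 4
Reactants: 6 6-chloro-9-{[2-(trimethylsilyl)ethoxy]methyl}-9H-purin-2-amine
Product: 7 6-[2-(trimethylsilyl)ethoxy]-9-{[2-(trimethylsilyl)ethoxy]methyl}-9H-purin-2-amine
Conditions: Me3SiCH2CH2OH, NaH, THF, 0 to 60 °C
Reagents that add atoms: 2-(trimethylsilyl)ethanol, C[Si](C)(C)CCO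
Why: Nucleophilic aromatic substitution of the C6 chloride by an alkoxide, the standard entry to O6-alkylguanines; the silylethyl ether has no benzylic protons, survives hydrogenolysis and falls off with acid at the end.

Step 5
Reactants: 7 6-[2-(trimethylsilyl)ethoxy]-9-{[2-(trimethylsilyl)ethoxy]methyl}-9H-purin-2-amine
Product: 8 N,N-bis(4-methoxybenzyl)-6-[2-(trimethylsilyl)ethoxy]-9-{[2-(trimethylsilyl)ethoxy]methyl}-9H-purin-2-amine
Conditions: NaH, PMBCl, Bu4NI (cat.), DMF, 0 °C to rt
Reagents that add atoms: 4-methoxybenzyl chloride, COc1ccc(CCl)cc1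
Why: Exhaustive N-alkylation of the deprotonated exocyclic amine (N9 and O6 are blocked, so the amide anion is the only strong nucleophile); it removes both N–H protons, which would otherwise consume the organolithiums of step 6.

Step 6
Reactants: 8 N,N-bis(4-methoxybenzyl)-6-[2-(trimethylsilyl)ethoxy]-9-{[2-(trimethylsilyl)ethoxy]methyl}-9H-purin-2-amine; 4 1-chloro-3-(dimethoxymethyl)-5-[4-(dimethoxymethyl)phenoxy]benzene
Product: 14 4-(dimethoxymethyl)-2-[4-(dimethoxymethyl)phenoxy]-6-Pur-phenol, via purin-8-yllithium 9 (not isolated), via lithiated chloro ether 10 (not isolated), via aryloxybenzyne 11 (not isolated), via biaryllithium 12 (not isolated), via dimethyl arylboronate 13 (not isolated)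
Conditions: LiTMP (from TMPH, n-BuLi), THF, −78 °C, 8 in excess; warm to −20 °C; B(OMe)3, −78 to 0 °C; H2O2, aq. NaOH, 0 °C to rt
Reagents that add atoms: hydrogen peroxide, OO
Why: Proposed new method: LiTMP removes C8–H of 8 (the only acidic C–H of the fully blocked purine) to give 9 and removes the ring hydrogen of 4 that lies between chlorine and the aryloxy oxygen (two cooperating inductive groups) to give 10, both of which persist at −78 °C. On warming, 10 loses LiCl (chloride, not aryloxide, is the leaving group) and gives 11, a benzyne with the aryloxy group next to the triple bond. The inductive pull of that oxygen distorts the aryne so that the carbanion 9 bonds to the remote terminus and the charge develops on the carbon beside oxygen, giving 12, whose lithium is held between the ether oxygen and N7 of the purine. B(OMe)3 captures 12 as 13 and alkaline H2O2 induces the 1,2-shift of the aryl group from boron to oxygen, so the C8–aryl bond and the phenol C–O bond are made in one flask; no ring is closed and no stereocentre is formed. The closest known reaction type is the addition of aryllithium or aryl Grignard reagents to 3-alkoxybenzynes generated from 3-haloanisoles, with electrophilic trapping of the resulting 2-metalated biaryl; new here is a purin-8-yl (azol-2-yl type) carbanion as the aryne nucleophile. The step needs three selectivities: the site of deprotonation of 4 (fixed by the two flanking heteroatoms), the direction of addition to 11 (fixed by the aryloxy group), and the choice of nucleophile. For the third, LiTMP is too hindered to add, no diisopropylamide is present because the same base is used for both deprotonations, and 8 is used in excess so that 9 outcompetes 10 for the aryne. Surplus 9 ends as protonated or 8-oxygenated purine, which is separable.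

Step 7
Reactants: 14 4-(dimethoxymethyl)-2-[4-(dimethoxymethyl)phenoxy]-6-Pur-phenol
Product: 15 5-(dimethoxymethyl)-1-[4-(dimethoxymethyl)phenoxy]-2-(methoxymethoxy)-3-Pur-benzene
Conditions: NaH, MOMCl, THF/DMF, 0 °C to rt
Reagents that add atoms: chloromethyl methyl ether, COCCl
Why: Williamson etherification of the hindered, hydrogen-bonded phenol through its sodium salt; the cap is needed because the free phenoxide would deactivate the para aldehyde in step 9 and be acylated in step 13, and a MOM ether survives base, hydrogenation and borane.

Step 8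
Reactants: 15 5-(dimethoxymethyl)-1-[4-(dimethoxymethyl)phenoxy]-2-(methoxymethoxy)-3-Pur-benzene
Product: 16 3-(4-formylphenoxy)-4-(methoxymethoxy)-5-Pur-benzaldehyde
Conditions: PPTS (cat.), acetone/H2O, rt
Reagents that add atoms: water, O
Why: Acetal hydrolysis; dimethyl acetals of benzaldehydes are cleaved by weak acid far faster than an aryl MOM ether, the SEM group or the silylethyl ether, so only the two aldehydes are released.

Step 9
Reactants: 16 3-(4-formylphenoxy)-4-(methoxymethoxy)-5-Pur-benzaldehyde; 17 methyl 2-{[(benzyloxy)carbonyl]amino}-2-(dimethoxyphosphoryl)acetate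
Product: 18 methyl (Z)-2-(Cbz-amino)-3-{4-[5-((Z)-2-(Cbz-amino)-3-methoxy-3-oxoprop-1-enyl)-2-(methoxymethoxy)-3-Pur-phenoxy]phenyl}acrylate
Conditions: 17 (2.4 equiv), DBU, CH2Cl2, 0 °C to rt
Reagents that add atoms: methyl 2-{[(benzyloxy)carbonyl]amino}-2-(dimethoxyphosphoryl)acetate (second equivalent of 17), COC(=O)C(NC(=O)OCc1ccccc1)P(=O)(OC)OC
Why: Twofold Horner–Wadsworth–Emmons olefination in which each aldehyde of 16 consumes one molecule of 17, so two equivalents of the phosphonate enter the product and a slight excess is used. N-Acyl phosphonoglycinates give the (Z)-dehydroamino esters (aryl cis to nitrogen) with high selectivity, and both aldehydes are unhindered and now electronically alike.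

Step 10
Reactants: 18 methyl (Z)-2-(Cbz-amino)-3-{4-[5-((Z)-2-(Cbz-amino)-3-methoxy-3-oxoprop-1-enyl)-2-(methoxymethoxy)-3-Pur-phenoxy]phenyl}acrylate
Product: 19 methyl (S)-2-(Cbz-amino)-3-{4-[5-((S)-2-(Cbz-amino)-3-methoxy-3-oxopropyl)-2-(methoxymethoxy)-3-Pur-phenoxy]phenyl}propanoate
Conditions: [Rh(cod)((S,S)-Et-DuPhos)]BF4 (cat.), H2 (5 bar), MeOH/THF, rt
Reagents that add atoms: none
Why: Rhodium-catalysed asymmetric hydrogenation of (Z)-α-(acylamino)acrylates; each enamide chelates the cationic monovalent rhodium through C=C and the carbamate carbonyl, and the (S,S)-ligand delivers H2 to the same enantioface of both arms, so both new stereocentres are S by catalyst control. The two events are independent, so the minor (R,S) diastereomer is removed by chromatography; the homogeneous catalyst does not touch Cbz or PMB groups.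

Step 11
Reactants: 19 methyl (S)-2-(Cbz-amino)-3-{4-[5-((S)-2-(Cbz-amino)-3-methoxy-3-oxopropyl)-2-(methoxymethoxy)-3-Pur-phenoxy]phenyl}propanoate
Product: 20 (S)-2-(Cbz-amino)-3-{4-[5-((S)-2-(Cbz-amino)-2-carboxyethyl)-2-(methoxymethoxy)-3-Pur-phenoxy]phenyl}propanoic acid
Conditions: LiOH, THF/H2O, 0 °C; then 0.5 M HCl to pH 4, 0 °C
Reagents that add atoms: lithium hydroxide, [Li+].[OH-]
Why: Saponification; carbamate-protected α-amino esters are hydrolysed at 0 °C without racemisation, and the brief cold acidification to pH 4 does not affect the acid-labile groups.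

Step 12
Reactants: 20 (S)-2-(Cbz-amino)-3-{4-[5-((S)-2-(Cbz-amino)-2-carboxyethyl)-2-(methoxymethoxy)-3-Pur-phenoxy]phenyl}propanoic acid
Product: 21 bis(pentafluorophenyl) ester of 20
Conditions: C6F5OH, EDC·HCl, CH2Cl2, 0 °C to rt
Reagents that add atoms: pentafluorophenol, Oc1c(F)c(F)c(F)c(F)c1F
Why: Carbodiimide esterification to isolable active esters; the carbamate on nitrogen suppresses oxazolone formation, so the α-centres keep their configuration.

Step 13
Reactants: 21 bis(pentafluorophenyl) ester of 20
Product: 23 (3S,6S)-piperazine-2,5-dione bridged between C3 (benzyl arm of ring B) and C6 (benzyl arm of ring A) by the diaryl ether with ring A carrying OMOM and Pur, via diamine bis(pentafluorophenyl) ester 22 (not isolated)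
Conditions: H2 (1 bar), Pd/C, 4-pyrrolidinopyridine (cat.), dioxane, 90 °C, slow addition of 21 (high dilution)
Reagents that add atoms: none
Why: Hydrogenolysis of both Cbz groups releases the amines in hot dilute solution, where each can only acylate the active ester of the other arm (attack on its own arm would give a three-membered ring). The first amide closes the 14-membered ring, and either head-to-tail pairing is productive; the second closes the six-membered ring once the amide reaches its cis rotamer at 90 °C. No stereocentre is touched.

Step 14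
Reactants: 23 (3S,6S)-piperazine-2,5-dione bridged between C3 and C6 by the diaryl ether with ring A carrying OMOM and Pur
Product: 24 (2S,5S)-piperazine bridged between C2 (benzyl arm of ring B) and C5 (benzyl arm of ring A) by the diaryl ether with ring A carrying OMOM and Pur
Conditions: BH3·THF, THF, 65 °C; then MeOH, 65 °C
Reagents that add atoms: none
Why: Borane reduction of a secondary bis-lactam to the piperazine, the usual conversion of diketopiperazines; the non-basic conditions do not epimerise the α-centres, ethers and the alkoxypurine are inert, and methanolysis breaks the amine–borane adducts.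

Step 15
Reactants: 24 (2S,5S)-piperazine bridged between C2 and C5 by the diaryl ether with ring A carrying OMOM and Pur
Product: 26 guanipiperazine A, via N9-hydroxymethyl guanine 25 (not isolated)
Conditions: TFA, anisole, 65 °C; then NH3, MeOH, rt
Reagents that add atoms: none
Why: Global acidolysis: the MOM acetal is cleaved, the SEM and silylethyl groups fragment to ethene and a silyl trifluoroacetate, and both PMB groups leave as cations that anisole captures. Ammonia then releases formaldehyde from N9–CH2OH and from any N-hydroxymethyl adducts on the piperazine; the diaryl ether, phenol, piperazine and guanine are stable to these conditions.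

## Compound list

1 | 3-chloro-5-hydroxybenzaldehyde | O=Cc1cc(O)cc(Cl)c1 | starting material
2 | 4-fluorobenzaldehyde | O=Cc1ccc(F)cc1 | starting material
3 | 3-chloro-5-(4-formylphenoxy)benzaldehyde | O=Cc1ccc(Oc2cc(Cl)cc(C=O)c2)cc1 | intermediate
4 | 1-chloro-3-(dimethoxymethyl)-5-[4-(dimethoxymethyl)phenoxy]benzene | COC(OC)c1cc(Cl)cc(Oc2ccc(C(OC)OC)cc2)c1 | intermediate
5 | 2-amino-6-chloropurine | Nc1nc(Cl)c2nc[nH]c2n1 | starting material
6 | 6-chloro-9-{[2-(trimethylsilyl)ethoxy]methyl}-9H-purin-2-amine | Nc1nc(Cl)c2ncn(COCC[Si](C)(C)C)c2n1 | intermediate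
7 | 6-[2-(trimethylsilyl)ethoxy]-9-{[2-(trimethylsilyl)ethoxy]methyl}-9H-purin-2-amine | Nc1nc(OCC[Si](C)(C)C)c2ncn(COCC[Si](C)(C)C)c2n1 | intermediate
8 | N,N-bis(4-methoxybenzyl)-6-[2-(trimethylsilyl)ethoxy]-9-{[2-(trimethylsilyl)ethoxy]methyl}-9H-purin-2-amine (Pur–H) | COc1ccc(CN(Cc2ccc(OC)cc2)c2nc(OCC[Si](C)(C)C)c3ncn(COCC[Si](C)(C)C)c3n2)cc1 | intermediate
9 | Pur–Li (8-lithio derivative of 8) | COc1ccc(CN(Cc2ccc(OC)cc2)c2nc(OCC[Si](C)(C)C)c3nc([Li])n(COCC[Si](C)(C)C)c3n2)cc1 | intermediate
10 | {2-chloro-4-(dimethoxymethyl)-6-[4-(dimethoxymethyl)phenoxy]phenyl}lithium | COC(OC)c1cc(Cl)c([Li])c(Oc2ccc(C(OC)OC)cc2)c1 | intermediate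
11 | 5-(dimethoxymethyl)-3-[4-(dimethoxymethyl)phenoxy]benzyne | COC(OC)C1=CC#CC(Oc2ccc(C(OC)OC)cc2)=C1 | intermediate
12 | {4-(dimethoxymethyl)-2-[4-(dimethoxymethyl)phenoxy]-6-Pur-phenyl}lithium | COC(OC)c1cc(-c2nc3c(OCC[Si](C)(C)C)nc(N(Cc4ccc(OC)cc4)Cc4ccc(OC)cc4)nc3n2COCC[Si](C)(C)C)c([Li])c(Oc2ccc(C(OC)OC)cc2)c1 | intermediate
13 | dimethyl {4-(dimethoxymethyl)-2-[4-(dimethoxymethyl)phenoxy]-6-Pur-phenyl}boronate | COC(OC)c1cc(-c2nc3c(OCC[Si](C)(C)C)nc(N(Cc4ccc(OC)cc4)Cc4ccc(OC)cc4)nc3n2COCC[Si](C)(C)C)c(B(OC)OC)c(Oc2ccc(C(OC)OC)cc2)c1 | intermediate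
14 | 4-(dimethoxymethyl)-2-[4-(dimethoxymethyl)phenoxy]-6-Pur-phenol | COC(OC)c1cc(-c2nc3c(OCC[Si](C)(C)C)nc(N(Cc4ccc(OC)cc4)Cc4ccc(OC)cc4)nc3n2COCC[Si](C)(C)C)c(O)c(Oc2ccc(C(OC)OC)cc2)c1 | intermediate
15 | 5-(dimethoxymethyl)-1-[4-(dimethoxymethyl)phenoxy]-2-(methoxymethoxy)-3-Pur-benzene | COC(OC)c1cc(-c2nc3c(OCC[Si](C)(C)C)nc(N(Cc4ccc(OC)cc4)Cc4ccc(OC)cc4)nc3n2COCC[Si](C)(C)C)c(OCOC)c(Oc2ccc(C(OC)OC)cc2)c1 | intermediate
16 | 3-(4-formylphenoxy)-4-(methoxymethoxy)-5-Pur-benzaldehyde | O=Cc1ccc(Oc2cc(C=O)cc(-c3nc4c(OCC[Si](C)(C)C)nc(N(Cc5ccc(OC)cc5)Cc5ccc(OC)cc5)nc4n3COCC[Si](C)(C)C)c2OCOC)cc1 | intermediate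
17 | methyl 2-{[(benzyloxy)carbonyl]amino}-2-(dimethoxyphosphoryl)acetate (racemic) | COC(=O)C(NC(=O)OCc1ccccc1)P(=O)(OC)OC | starting material
18 | methyl (Z)-2-(Cbz-amino)-3-{4-[5-((Z)-2-(Cbz-amino)-3-methoxy-3-oxoprop-1-enyl)-2-(methoxymethoxy)-3-Pur-phenoxy]phenyl}acrylate | COC(=O)/C(NC(=O)OCc1ccccc1)=C/c1ccc(Oc2cc(/C=C(\NC(=O)OCc3ccccc3)C(=O)OC)cc(-c3nc4c(OCC[Si](C)(C)C)nc(N(Cc5ccc(OC)cc5)Cc5ccc(OC)cc5)nc4n3COCC[Si](C)(C)C)c2OCOC)cc1 | intermediate
19 | methyl (S)-2-(Cbz-amino)-3-{4-[5-((S)-2-(Cbz-amino)-3-methoxy-3-oxopropyl)-2-(methoxymethoxy)-3-Pur-phenoxy]phenyl}propanoate | COC(=O)[C@H](Cc1ccc(Oc2cc(C[C@H](NC(=O)OCc3ccccc3)C(=O)OC)cc(-c3nc4c(OCC[Si](C)(C)C)nc(N(Cc5ccc(OC)cc5)Cc5ccc(OC)cc5)nc4n3COCC[Si](C)(C)C)c2OCOC)cc1)NC(=O)OCc1ccccc1 | intermediate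
20 | (S)-2-(Cbz-amino)-3-{4-[5-((S)-2-(Cbz-amino)-2-carboxyethyl)-2-(methoxymethoxy)-3-Pur-phenoxy]phenyl}propanoic acid | OC(=O)[C@H](Cc1ccc(Oc2cc(C[C@H](NC(=O)OCc3ccccc3)C(=O)O)cc(-c3nc4c(OCC[Si](C)(C)C)nc(N(Cc5ccc(OC)cc5)Cc5ccc(OC)cc5)nc4n3COCC[Si](C)(C)C)c2OCOC)cc1)NC(=O)OCc1ccccc1 | intermediate
21 | bis(pentafluorophenyl) ester of 20 | O=C(Oc1c(F)c(F)c(F)c(F)c1F)[C@H](Cc1ccc(Oc2cc(C[C@H](NC(=O)OCc3ccccc3)C(=O)Oc3c(F)c(F)c(F)c(F)c3F)cc(-c3nc4c(OCC[Si](C)(C)C)nc(N(Cc5ccc(OC)cc5)Cc5ccc(OC)cc5)nc4n3COCC[Si](C)(C)C)c2OCOC)cc1)NC(=O)OCc1ccccc1 | intermediate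
22 | bis(pentafluorophenyl) ester of the (S,S)-diamino diacid (both Cbz groups removed from 21) | O=C(Oc1c(F)c(F)c(F)c(F)c1F)[C@H](Cc1ccc(Oc2cc(C[C@H](N)C(=O)Oc3c(F)c(F)c(F)c(F)c3F)cc(-c3nc4c(OCC[Si](C)(C)C)nc(N(Cc5ccc(OC)cc5)Cc5ccc(OC)cc5)nc4n3COCC[Si](C)(C)C)c2OCOC)cc1)N | intermediate
23 | (3S,6S)-piperazine-2,5-dione bridged between C3 (benzyl arm of ring B) and C6 (benzyl arm of ring A) by the diaryl ether; ring A carries OMOM and Pur | C[Si](C)(C)CCOCn1c(-c3cc4cc(c3OCOC)Oc3ccc(cc3)C[C@H]3C(=O)N[C@H](C(=O)N3)C4)nc2c(OCC[Si](C)(C)C)nc(N(Cc5ccc(OC)cc5)Cc5ccc(OC)cc5)nc21 | intermediate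
24 | (2S,5S)-piperazine bridged between C2 (benzyl arm of ring B) and C5 (benzyl arm of ring A) by the diaryl ether; ring A carries OMOM and Pur | C[Si](C)(C)CCOCn1c(-c3cc4cc(c3OCOC)Oc3ccc(cc3)C[C@H]3CN[C@H](CN3)C4)nc2c(OCC[Si](C)(C)C)nc(N(Cc5ccc(OC)cc5)Cc5ccc(OC)cc5)nc21 | intermediate
25 | guanipiperazine A carrying a hydroxymethyl group on N9 | Nc1nc2n(CO)c(-c3cc4cc(c3O)Oc3ccc(cc3)C[C@H]3CN[C@H](CN3)C4)nc2c(=O)[nH]1 | intermediate
26 | guanipiperazine A | Nc1nc2nc(-c3cc4cc(c3O)Oc3ccc(cc3)C[C@H]3CN[C@H](CN3)C4)[nH]c2c(=O)[nH]1 | target

## Step count and risk assessment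

Total step count: 15. Longest linear sequence: 13 steps (5 to 26 through steps 3 to 15); the diaryl ether branch (steps 1 and 2) joins at step 6.

**Step 6 (key step, new method).**
- **What may go wrong:** addition of the delocalised purinyl anion 9 to the aryne may be slower than self-addition of 10, giving chloro-biaryl ether oligomers. The aryllithium 12 may also be protonated by the liberated amine before borylation, giving the arylpurine without the hydroxyl.
- **Fallback (known chemistry, bonds made in two separate operations):** from 4, deprotonation at −78 °C with LiTMP in the presence of B(OiPr)3, so that the anion is borylated before chloride is lost, followed by H2O2/NaOH, gives 2-chloro-4-(dimethoxymethyl)-6-[4-(dimethoxymethyl)phenoxy]phenol F1. Etherification with MOMCl/NaH gives its methoxymethyl ether F2. Purine 8 is zincated at C8 with TMPZnCl·LiCl to the purin-8-ylzinc chloride F3. A Negishi coupling of F3 with the aryl chloride F2 (Pd(OAc)2, XPhos, THF, 65 °C) returns to the route at 15.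

**Step 13 (double lactamisation).**
- **What may go wrong:** the first amide bond has to close a strained 14-membered cyclophane, so intermolecular acylation can outrun it and give oligomers. The second closure needs rotation of the new amide to its cis form, which may be slow enough for the remaining active ester to react between molecules.
- **Fallback (closure at the aldehyde oxidation level through reversible imine bonds):** from 19, reduction with i-Bu2AlH at −78 °C gives the bis(N-Cbz α-amino aldehyde) F4. Hydrogenolysis at high dilution (H2, Pd/C, MeOH, a little AcOH) frees both amines. They condense head-to-tail with the aldehyde of the other arm to the macrocyclic 2,5-dihydropyrazine F5, which is hydrogenated in the same flask. The route is rejoined at 24, and steps 11 to 14 are bypassed. The weak point of this variant is the configurational lability of α-amino aldehydes and of F5, which is why it is not the first choice.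

**Step 15 (global deprotection).**
- **What may go wrong:** removal of the second PMB group from N2 may stall. The formaldehyde and benzyl cations set free together may recombine with the piperazine nitrogens or with ring B.
- **Fallback (two stages on orthogonal triggers):** from 24, Bu4NF with ethylenediamine in THF at 65 °C removes the two silicon-based groups and gives the MOM-protected N2,N2-bis(4-methoxybenzyl) guanine F6. TFA/anisole at 65 °C then has to cleave only the PMB and MOM groups and gives 26.

**Step 5 (double N-benzylation).**
- **What may go wrong:** alkylation may stop at the mono-benzyl stage or go to a ring nitrogen (N1 or N3), giving mixtures that still carry an N–H.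
- **Fallback (C–N bond made from the other side):** from 7, non-aqueous diazotisation–iodination (t-BuONO, CH2I2, CuI, THF, 65 °C) gives 2-iodo-6-[2-(trimethylsilyl)ethoxy]-9-{[2-(trimethylsilyl)ethoxy]methyl}-9H-purine F7. A Buchwald–Hartwig amination with bis(4-methoxybenzyl)amine (Pd2(dba)3, Xantphos, Cs2CO3, dioxane, 100 °C) returns to 8.

## Further compounds

F1 | step 6 | 2-chloro-4-(dimethoxymethyl)-6-[4-(dimethoxymethyl)phenoxy]phenol | COC(OC)c1cc(Cl)c(O)c(Oc2ccc(C(OC)OC)cc2)c1
F2 | step 6 | 1-chloro-5-(dimethoxymethyl)-3-[4-(dimethoxymethyl)phenoxy]-2-(methoxymethoxy)benzene | COC(OC)c1cc(Cl)c(OCOC)c(Oc2ccc(C(OC)OC)cc2)c1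
F3 | step 6 | Pur–ZnCl (purin-8-ylzinc chloride from 8) | COc1ccc(CN(Cc2ccc(OC)cc2)c2nc(OCC[Si](C)(C)C)c3nc([Zn]Cl)n(COCC[Si](C)(C)C)c3n2)cc1
F4 | step 13 | benzyl N-[(S)-1-oxo-3-{4-[5-((S)-2-(Cbz-amino)-3-oxopropyl)-2-(methoxymethoxy)-3-Pur-phenoxy]phenyl}propan-2-yl]carbamate (bis-aldehyde from 19) | O=C[C@H](Cc1ccc(Oc2cc(C[C@H](NC(=O)OCc3ccccc3)C=O)cc(-c3nc4c(OCC[Si](C)(C)C)nc(N(Cc5ccc(OC)cc5)Cc5ccc(OC)cc5)nc4n3COCC[Si](C)(C)C)c2OCOC)cc1)NC(=O)OCc1ccccc1
F5 | step 13 | (2S,5S)-2,5-dihydropyrazine bridged between C2 (benzyl arm of ring B) and C5 (benzyl arm of ring A) by the diaryl ether; ring A carries OMOM and Pur | C[Si](C)(C)CCOCn1c(-c3cc4cc(c3OCOC)Oc3ccc(cc3)C[C@H]3C=N[C@H](C=N3)C4)nc2c(OCC[Si](C)(C)C)nc(N(Cc5ccc(OC)cc5)Cc5ccc(OC)cc5)nc21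
F6 | step 15 | N2,N2-bis(4-methoxybenzyl) O-methoxymethyl guanipiperazine A | COCOc1c(-c2nc3c(=O)[nH]c(N(Cc4ccc(OC)cc4)Cc4ccc(OC)cc4)nc3[nH]2)cc2cc1Oc1ccc(cc1)C[C@H]1CN[C@H](CN1)C2
F7 | step 5 | 2-iodo-6-[2-(trimethylsilyl)ethoxy]-9-{[2-(trimethylsilyl)ethoxy]methyl}-9H-purine | Ic1nc(OCC[Si](C)(C)C)c2ncn(COCC[Si](C)(C)C)c2n1
A1 | alternative 1 | N,N'-di-Boc guanipiperazine A | Nc1nc2nc(-c3cc4cc(c3O)Oc3ccc(cc3)C[C@H]3CN(C(=O)OC(C)(C)C)[C@H](CN3C(=O)OC(C)(C)C)C4)[nH]c2c(=O)[nH]1
A2 | alternative 1 | N,N'-di-Boc macrocyclic salicylaldehyde (ring A carries CHO in place of the purine) | O=Cc1cc2cc(c1O)Oc1ccc(cc1)C[C@H]1CN(C(=O)OC(C)(C)C)[C@H](CN1C(=O)OC(C)(C)C)C2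
A3 | alternative 1 | 2,5,6-triaminopyrimidin-4(3H)-one | Nc1nc(N)c(N)c(=O)[nH]1
A4 | alternative 2 | 14-membered cyclophane dipeptide with phthalimide and 8-aminoquinoline amide | O=C1N[C@H](C(=O)Nc2cccc3cccnc23)Cc2ccc(cc2)Oc2cc(ccc2OCc2ccccc2)C[C@@H]1N1C(=O)c2ccccc2C1=O
A5 | alternative 2 | N-phthaloyl-O-benzyl-3-(4-iodophenoxy)-L-tyrosyl-L-alanine 8-aminoquinoline amide | C[C@H](NC(=O)[C@H](Cc1ccc(OCc2ccccc2)c(Oc2ccc(I)cc2)c1)N1C(=O)c2ccccc2C1=O)C(=O)Nc1cccc2cccnc12
A6 | alternative 3 | N,N'-di-Cbz macrocyclic methyl salicylate | COC(=O)c1cc2cc(c1O)Oc1ccc(cc1)C[C@H]1CN(C(=O)OCc3ccccc3)[C@H](CN1C(=O)OCc1ccccc1)C2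
A7 | alternative 3 | N,N'-di-Cbz (2S,5S)-piperazine with a 4-aryloxyacetoacetate arm and a vinamidinium arm (hexafluorophosphate) | COC(=O)CC(=O)COc1ccc(cc1)C[C@H]1CN(C(=O)OCc2ccccc2)[C@H](CN1C(=O)OCc1ccccc1)CC(C=[N+](C)C)=CN(C)C.F[P-](F)(F)(F)(F)F
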